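The earlier runs and the new flask were computed with made-up constants; the scatter is artificial.

| setting | oak | cedar | south-east | north-east |
|---|---|---|---|---|
| substrate | 0.30 M | 0.30 M | 0.30 M | 0.30 M |
| solid reagent | 0.30 M | 0.30 M | 0.300 M | 0.300 M |
| free catalyst | 0.30 mM | 0.30 mM | 0.30 mM | 0.30 mM |
| added ligand | 0.095 mM | 0.14 mM | 0.19 mM | 0.19 mM |
| remark | run made earlier | run made earlier |  |  |
| time |  |  | 20 h | 40 h |

| run | time / h | product / % | substrate / % | catalyst intermediate B / % |
|---|---|---|---|---|
| oak | 1.33 | 4 | 96 | 0 |
| oak | 4.00 | 9 | 89 | 0 |
| oak | 8.00 | 21 | 79 | 0 |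
| oak | 10.0 | 26 | 72 | 2 |
| oak | 15.0 | 42 | 57 | 0 |
| oak | 20.0 | 54 | 42 | 1 |
| cedar | 1.33 | 0 | 99 | 0 |
| cedar | 4.00 | 8 | 91 | 3 |
| cedar | 8.00 | 17 | 83 | 1 |
| cedar | 10.0 | 23 | 78 | 0 |
| cedar | 15.0 | 36 | 62 | 0 |
| cedar | 20.0 | 50 | 50 | 0 |

(readings scatter by 1.5 percentage points)

1. which of these there is most of at the end, counted by the substrate in it, south-east (product / catalyst intermediate B / substrate)
2. which of these there is most of at the end, counted by the substrate in it, north-east (product / catalyst intermediate B / substrate)
3. the largest of these amounts at the end, in percent of the substrate charged, south-east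
4. the largest of these amounts at the end, in percent of the substrate charged, north-east

If each added ligand holds one free catalyst, the uncaptured share of the catalyst charge is f = 1 − ligand/catalyst. That is 0.683 in oak, 0.533 in cedar, and 0.367 in south-east and north-east. Full conversion costs N = 1000 turnovers of the catalyst charge. Oak's product grows about linearly, with 26% at 10.0 h and 54% at 20.0 h. So I write the converted fraction as X = νft/N.

Which numbers matter? The solid reagent charge is unchanged across the runs, so I assign it no error. In my reckoning the substrate charge cancels if ν was measured at that same charge, as here. A fractional error in the catalyst charge of south-east comes through 2.73 times over, and one in its ligand charge 1.73 times, because f is a difference. A cedar reading off by 1.5 percentage points moves my south-east X by 2.2 points.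

Now the number. Oak gives ν = 39.5 h⁻¹ and cedar 46.9 h⁻¹, so the readings show ν rising with ligand. I carry ν, the turnovers per hour per uncaptured catalyst (turnover frequency). Continued straight in ligand, my estimate is 55.1 h⁻¹. My reckoning then gives 40.4% product in south-east, so substrate leads there at 59.6%, and 80.7% product in north-east.

The forecast differs in the amounts, with substrate leading at 54% in south-east and product at 88% in north-east, on the view that “added ligand inhibits only mildly”.

South-east ends with substrate leading at 60.1%, and north-east with product at 77.1%.

    partner + free catalyst ⇌ catalyst intermediate A (K = 69.0 M⁻¹, k = 0.600 M⁻¹ s⁻¹)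
    substrate + catalyst intermediate A → catalyst intermediate B (k = 1.30 M⁻¹ s⁻¹)
    catalyst intermediate B ⇌ free catalyst + product (K = 0.770 M, k = 13.0 s⁻¹)
    solid reagent ⇌ partner, rate k4*(cs4 - [partner]) while solid is left; crystals form when [partner] > cs4 (solubility = 42.0 mM, k = 1.40 × 10⁻⁴ s⁻¹)
    free catalyst + added ligand ⇌ idle complex, settled at all times (K = 2.00 × 10⁵ M⁻¹)

Counted back, ν is 54.3 h⁻¹ in south-east and 52.6 h⁻¹ in north-east. In south-east at 8.23 h, partner is made 1.02 times as fast as it is used, each step taken net, and catalyst intermediate A falls back at 0.026 of the rate at which it goes on. In the neighbour flask charged with 0.12 M of substrate, 84.5% product after 20 h gives ν = 46.1 h⁻¹, lower than in south-east.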